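The route rests on disconnecting the alkyl C–O bond of the lactone, between the ring oxygen and allylic C2. Three catalytic vinylogous aldol additions build the chain; a chromium allylation closes the 14-membered carbocycle and, through its chair transition state, gives the C1/C2-syn γ-hydroxy ester, epimeric to the target at C2. The key step acts on the derived, fully silylated macrocyclic hydroxy acid: an invertive intramolecular Mitsunobu lactonisation forms the O–C2 bond by SN2 displacement and so, in one operation, closes the α-methylene-γ-lactone ring, corrects C2 and creates the trans ring fusion. It exploits that C2 is a secondary allylic carbinol carbon γ to carboxyl carbon C16 on the 14-membered ring.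

Key step: step 15

Numbering used below: ring carbons run C1 (ring-fusion CH), C2 (lactone O–CH), C3=C4(Me), C5, C6 (OH), C7=C8(Me), C9, C10 (OAc), C11=C12(Me), C13, C14 (OAc); C15 is the acrylate α-carbon, C16 the carbonyl carbon, C17 the exo-methylene carbon; the target is (1S,2S,6S,10S,14S), trans-fused. TES = triethylsilyl, TBS = tert-butyldimethylsilyl.

Assumption: the "(S,S)-bisphosphoramide catalyst" of steps 3, 6 and 9 (two (S)-N,N′-dimethyl-1,1′-binaphthyl-2,2′-diamine phosphoramide units, each phosphorus also bound to one nitrogen of an N,N′-dimethylpentane-1,5-diamine linker) is taken as an available catalyst.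

Step 1
Reactants: 1 3-methylbut-2-enoyl chloride; 2 morpholine
Product: 3 4-(3-methylbut-2-enoyl)morpholine
Conditions: Et3N, CH2Cl2, 0 °C → rt
Reagents that add atoms: none
Why: N-acylation of the secondary amine by the acid chloride (amide formation), Et3N taking up the HCl.

Step 2
Reactants: 3 4-(3-methylbut-2-enoyl)morpholine
Product: 4 (Z)-4-[1-(tert-butyldimethylsilyloxy)-3-methylbuta-1,3-dien-1-yl]morpholine
Conditions: KN(SiMe3)2, TBSCl, THF, −78 °C
Reagents that add atoms: tert-butyldimethylsilyl chloride, CC(C)(C)[Si](C)(C)Cl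
Why: γ-deprotonation of the β,β-dimethyl enamide and O-silylation of the extended enolate (silyl dienol ether formation) give the N,O-silyl dienyl ketene acetal, Z at the new C=C because the morpholine avoids allylic strain.

Step 3
Reactants: 5 acrolein; 4 silyl dienyl ketene acetal
Product: 6 (2E,5S)-5-hydroxy-3-methyl-1-(morpholin-4-yl)hepta-2,6-dien-1-one
Conditions: SiCl4, (S,S)-bisphosphoramide catalyst (5 mol %), i-Pr2NEt (10 mol %), CH2Cl2, −78 °C; sat. aq. NaHCO3
Reagents that add atoms: none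
Why: Lewis-base-activated SiCl4 vinylogous Mukaiyama aldol addition, in which the dienolate attacks through its γ-carbon the Si face of the catalyst-bound aldehyde (catalyst control), should set (S)-C14 and, from the s-trans diene, the E C11=C12 olefin.

Step 4
Reactants: 6 (2E,5S)-5-hydroxy-3-methyl-1-(morpholin-4-yl)hepta-2,6-dien-1-one
Product: 7 (2E,5S)-3-methyl-1-(morpholin-4-yl)-5-(triethylsilyloxy)hepta-2,6-dien-1-one
Conditions: TESCl, imidazole, CH2Cl2, 0 °C
Reagents that add atoms: triethylsilyl chloride, CC[Si](CC)(CC)Cl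
Why: silyl ether formation masks O14 through the reductions and aldol steps and can later be removed selectively next to TBS for exchange against acetate.

Step 5
Reactants: 7 (2E,5S)-3-methyl-1-(morpholin-4-yl)-5-(triethylsilyloxy)hepta-2,6-dien-1-one
Product: 8 (2E,5S)-3-methyl-5-(triethylsilyloxy)hepta-2,6-dienal
Conditions: i-Bu2AlH, THF, −78 °C; aq. Rochelle salt
Reagents that add atoms: none
Why: partial hydride reduction of the morpholine amide, which like an N-methoxy-N-methylamide stops at the aldehyde oxidation level at −78 °C, should give the E enal with the vinyl group untouched.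

Step 6
Reactants: 8 (2E,5S)-3-methyl-5-(triethylsilyloxy)hepta-2,6-dienal; 4 silyl dienyl ketene acetal
Product: 9 (2E,5S,6E,9S)-5-hydroxy-3,7-dimethyl-1-(morpholin-4-yl)-9-(triethylsilyloxy)undeca-2,6,10-trien-1-one
Conditions: SiCl4, (S,S)-bisphosphoramide catalyst (5 mol %), i-Pr2NEt (10 mol %), CH2Cl2, −78 °C; sat. aq. NaHCO3
Reagents that add atoms: none
Why: second catalytic vinylogous Mukaiyama aldol addition, again by Si-face attack on the enal under catalyst control, should set (S)-C10 and the E C7=C8 olefin.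

Step 7
Reactants: 9 (2E,5S,6E,9S)-5-hydroxy-3,7-dimethyl-1-(morpholin-4-yl)-9-(triethylsilyloxy)undeca-2,6,10-trien-1-one
Product: 10 (2E,5S,6E,9S)-3,7-dimethyl-1-(morpholin-4-yl)-5,9-bis(triethylsilyloxy)undeca-2,6,10-trien-1-one
Conditions: TESCl, imidazole, CH2Cl2, 0 °C
Reagents that add atoms: triethylsilyl chloride, CC[Si](CC)(CC)Cl
Why: silyl ether formation gives O10 the same protecting group as O14, since both become acetates at the end.

Step 8
Reactants: 10 (2E,5S,6E,9S)-3,7-dimethyl-1-(morpholin-4-yl)-5,9-bis(triethylsilyloxy)undeca-2,6,10-trien-1-one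
Product: 11 (2E,5S,6E,9S)-3,7-dimethyl-5,9-bis(triethylsilyloxy)undeca-2,6,10-trienal
Conditions: i-Bu2AlH, THF, −78 °C; aq. Rochelle salt
Reagents that add atoms: none
Why: partial reduction of the morpholine amide to the aldehyde oxidation level, as in step 5.

Step 9
Reactants: 11 (2E,5S,6E,9S)-3,7-dimethyl-5,9-bis(triethylsilyloxy)undeca-2,6,10-trienal; 4 silyl dienyl ketene acetal
Product: 12 (2E,5S,6E,9S,10E,13S)-5-hydroxy-3,7,11-trimethyl-1-(morpholin-4-yl)-9,13-bis(triethylsilyloxy)pentadeca-2,6,10,14-tetraen-1-one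
Conditions: SiCl4, (S,S)-bisphosphoramide catalyst (5 mol %), i-Pr2NEt (10 mol %), CH2Cl2, −78 °C; sat. aq. NaHCO3
Reagents that add atoms: none
Why: third catalytic vinylogous Mukaiyama aldol addition (Si-face attack, catalyst control) should set (S)-C6 and the E C3=C4 olefin.

Step 10
Reactants: 12 (2E,5S,6E,9S,10E,13S)-5-hydroxy-3,7,11-trimethyl-1-(morpholin-4-yl)-9,13-bis(triethylsilyloxy)pentadeca-2,6,10,14-tetraen-1-one
Product: 13 (2E,5S,6E,9S,10E,13S)-5-(tert-butyldimethylsilyloxy)-3,7,11-trimethyl-1-(morpholin-4-yl)-9,13-bis(triethylsilyloxy)pentadeca-2,6,10,14-tetraen-1-one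
Conditions: TBSCl, imidazole, DMF, rt
Reagents that add atoms: tert-butyldimethylsilyl chloride, CC(C)(C)[Si](C)(C)Cl
Why: silyl ether formation with the more robust TBS group keeps O6 protected while O10 and O14 are later unmasked and acetylated.

Step 11
Reactants: 13 (2E,5S,6E,9S,10E,13S)-5-(tert-butyldimethylsilyloxy)-3,7,11-trimethyl-1-(morpholin-4-yl)-9,13-bis(triethylsilyloxy)pentadeca-2,6,10,14-tetraen-1-one
Product: 14 (2E,5S,6E,9S,10E,13S)-5-(tert-butyldimethylsilyloxy)-3,7,11-trimethyl-9,13-bis(triethylsilyloxy)pentadeca-2,6,10,14-tetraenal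
Conditions: i-Bu2AlH, THF, −78 °C; aq. Rochelle salt
Reagents that add atoms: none
Why: partial reduction of the morpholine amide gives the C2 enal, as in step 5.

Step 12
Reactants: 14 (2E,5S,6E,9S,10E,13S)-5-(tert-butyldimethylsilyloxy)-3,7,11-trimethyl-9,13-bis(triethylsilyloxy)pentadeca-2,6,10,14-tetraenal; 15 methyl 2-(bromomethyl)prop-2-enoate
Product: 16 methyl (2Z,4S,6E,8S,10E,12S,14E)-2-(bromomethyl)-12-(tert-butyldimethylsilyloxy)-6,10,14-trimethyl-16-oxo-4,8-bis(triethylsilyloxy)hexadeca-2,6,10,14-tetraenoate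
Conditions: second-generation Hoveyda–Grubbs catalyst (10 mol %), 15 (8 equiv), CH2Cl2, 40 °C
Reagents that add atoms: none
Why: olefin cross-metathesis, in which the ruthenium carbene loads onto the only monosubstituted olefin (the trisubstituted olefins and the enal do not initiate) and then engages the acrylate used in excess, should give the conjugated enoate with the ester trans to C14 (2Z), and a minor 2E isomer would converge in step 13.

Step 13
Reactants: 16 methyl (2Z,4S,6E,8S,10E,12S,14E)-2-(bromomethyl)-12-(tert-butyldimethylsilyloxy)-6,10,14-trimethyl-16-oxo-4,8-bis(triethylsilyloxy)hexadeca-2,6,10,14-tetraenoate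
Product: 18 methyl 2-[(1R,2R,3E,6S,7E,10S,11E,14S)-6-(tert-butyldimethylsilyloxy)-2-hydroxy-4,8,12-trimethyl-10,14-bis(triethylsilyloxy)cyclotetradeca-3,7,11-trien-1-yl]prop-2-enoate, via allylchromium dichloride 17 (not isolated)
Conditions: CrCl2 (10 equiv), THF, 25 °C, slow addition of 16 (final 0.003 M); aq. work-up
Reagents that add atoms: none
Why: Nozaki–Hiyama–Kishi-type allylation, in which divalent chromium reduces the allylic bromide to 17 and its γ-carbon C1 adds to the C2 enal through a closed chair transition state with the γ-substituent (cis to CH2Cr) axial, should give the C1/C2-syn adduct; the face is expected to be set by C14, whose hydrogen eclipses C1=C15 to avoid allylic strain while the C13 chain lies anti to the forming bond, leading to (1R,2R).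

Step 14
Reactants: 18 methyl 2-[(1R,2R,3E,6S,7E,10S,11E,14S)-6-(tert-butyldimethylsilyloxy)-2-hydroxy-4,8,12-trimethyl-10,14-bis(triethylsilyloxy)cyclotetradeca-3,7,11-trien-1-yl]prop-2-enoate
Product: 19 2-[(1R,2R,3E,6S,7E,10S,11E,14S)-6-(tert-butyldimethylsilyloxy)-2-hydroxy-4,8,12-trimethyl-10,14-bis(triethylsilyloxy)cyclotetradeca-3,7,11-trien-1-yl]prop-2-enoic acid
Conditions: LiOH, THF/MeOH/H2O, 0 °C → rt; then 0.5 M HCl to pH 4 at 0 °C, used at once
Reagents that add atoms: lithium hydroxide (hydroxide oxygen), [Li+].[OH-]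
Why: ester saponification leaves the silyl ethers intact, reopens any material that has closed through the acyl carbon to the cis-lactone F2, and the γ-hydroxy acid is taken on before it can relactonise with retention.

Step 15
Reactants: 19 2-[(1R,2R,3E,6S,7E,10S,11E,14S)-6-(tert-butyldimethylsilyloxy)-2-hydroxy-4,8,12-trimethyl-10,14-bis(triethylsilyloxy)cyclotetradeca-3,7,11-trien-1-yl]prop-2-enoic acid
Product: 21 (1R,2S,6S,10S,14S)-configured trans-fused α-methylene-γ-lactone of the 3E,7E,11E-cyclotetradecatriene core with TBS on O6 and TES on O10 and O14, via alkoxyphosphonium carboxylate 20 (not isolated)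
Conditions: PPh3, DIAD (slow addition), toluene/THF, 0 °C → rt, 0.005 M
Reagents that add atoms: none
Why: PPh3 and DIAD form a betaine that is protonated by the acrylic acid of 19 and then turns the only free hydroxyl, at C2, into the alkoxyphosphonium ion of zwitterion 20, whose carboxylate oxygen displaces triphenylphosphine oxide from C2 by backside attack. The closest known reaction type is the invertive intramolecular Mitsunobu lactonisation of γ-hydroxy acids. The five-membered lactone ring (O, C2, C1, C15, C16) closes in the 5-exo-tet mode. C2 is the only stereocentre that changes: SN2 inversion converts the (2R) carbinol into the (2S) lactone carbon, which with the untouched C1 gives the trans ring fusion. The step needs O-alkylation at C2 to win over closure through the acyl carbon (retention), over SN2′ attack at C4 (a seven-membered ring) and over elimination; the five-atom tether, the acidity of the acrylic acid (which favours the alkoxyphosphonium over an acyloxyphosphonium ion) and slow addition of DIAD at 0 °C should secure this. Chemoselectivity is built in, because O6, O10 and O14 are silylated and C2 carries the only free hydroxyl.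

Step 16
Reactants: 21 silylated trans-fused lactone
Product: 22 (1S,2S,6S,10S,14S)-configured trans-fused lactone with free hydroxyls at C10 and C14 and TBS on O6
Conditions: PPTS (cat.), MeOH/CH2Cl2, 0 °C
Reagents that add atoms: none
Why: mild acid-catalysed methanolysis should cleave the two triethylsilyl ethers much faster than the bulkier TBS ether, and the non-basic conditions should keep the lactone from migrating to O14.

Step 17
Reactants: 22 C10,C14-diol lactone
Product: 23 (1S,2S,6S,10S,14S)-configured trans-fused lactone with acetates at C10 and C14 and TBS on O6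
Conditions: Ac2O, pyridine, DMAP (cat.), CH2Cl2, 0 °C → rt
Reagents that add atoms: acetic anhydride, CC(=O)OC(C)=O
Why: DMAP-catalysed O-acetylation of both secondary alcohols, carried out directly after step 16, installs the two acetates while O6 stays silylated.

Step 18
Reactants: 23 diacetate TBS ether
Product: 24 CNP0418981.1, the (1S,2S,6S,10S,14S)-configured trans-fused α-methylene-γ-lactone with acetates at C10 and C14 and a free hydroxyl at C6
Conditions: HF·pyridine, pyridine/THF, 0 °C → rt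
Reagents that add atoms: none
Why: buffered fluoride-mediated desilylation removes the TBS ether without touching the acetates, the allylic systems or the α-methylene lactone.

Compound list
1 | 3-methylbut-2-enoyl chloride | CC(C)=CC(=O)Cl | starting material
2 | morpholine | C1COCCN1 | starting material
3 | 4-(3-methylbut-2-enoyl)morpholine | CC(C)=CC(=O)N1CCOCC1 | intermediate
4 | (Z)-4-[1-(tert-butyldimethylsilyloxy)-3-methylbuta-1,3-dien-1-yl]morpholine | C=C(C)/C=C(\O[Si](C)(C)C(C)(C)C)N1CCOCC1 | intermediate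
5 | acrolein (prop-2-enal) | C=CC=O | starting material
6 | (2E,5S)-5-hydroxy-3-methyl-1-(morpholin-4-yl)hepta-2,6-dien-1-one | C=C[C@@H](O)C/C(C)=C/C(=O)N1CCOCC1 | intermediate
7 | (2E,5S)-3-methyl-1-(morpholin-4-yl)-5-(triethylsilyloxy)hepta-2,6-dien-1-one | C=C[C@@H](O[Si](CC)(CC)CC)C/C(C)=C/C(=O)N1CCOCC1 | intermediate
8 | (2E,5S)-3-methyl-5-(triethylsilyloxy)hepta-2,6-dienal | C=C[C@@H](O[Si](CC)(CC)CC)C/C(C)=C/C=O | intermediate
9 | (2E,5S,6E,9S)-5-hydroxy-3,7-dimethyl-1-(morpholin-4-yl)-9-(triethylsilyloxy)undeca-2,6,10-trien-1-one | C=C[C@@H](O[Si](CC)(CC)CC)C/C(C)=C/[C@@H](O)C/C(C)=C/C(=O)N1CCOCC1 | intermediate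
10 | (2E,5S,6E,9S)-3,7-dimethyl-1-(morpholin-4-yl)-5,9-bis(triethylsilyloxy)undeca-2,6,10-trien-1-one | C=C[C@@H](O[Si](CC)(CC)CC)C/C(C)=C/[C@@H](O[Si](CC)(CC)CC)C/C(C)=C/C(=O)N1CCOCC1 | intermediate
11 | (2E,5S,6E,9S)-3,7-dimethyl-5,9-bis(triethylsilyloxy)undeca-2,6,10-trienal | C=C[C@@H](O[Si](CC)(CC)CC)C/C(C)=C/[C@@H](O[Si](CC)(CC)CC)C/C(C)=C/C=O | intermediate
12 | (2E,5S,6E,9S,10E,13S)-5-hydroxy-3,7,11-trimethyl-1-(morpholin-4-yl)-9,13-bis(triethylsilyloxy)pentadeca-2,6,10,14-tetraen-1-one | C=C[C@@H](O[Si](CC)(CC)CC)C/C(C)=C/[C@@H](O[Si](CC)(CC)CC)C/C(C)=C/[C@@H](O)C/C(C)=C/C(=O)N1CCOCC1 | intermediate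
13 | (2E,5S,6E,9S,10E,13S)-5-(tert-butyldimethylsilyloxy)-3,7,11-trimethyl-1-(morpholin-4-yl)-9,13-bis(triethylsilyloxy)pentadeca-2,6,10,14-tetraen-1-one | C=C[C@@H](O[Si](CC)(CC)CC)C/C(C)=C/[C@@H](O[Si](CC)(CC)CC)C/C(C)=C/[C@@H](O[Si](C)(C)C(C)(C)C)C/C(C)=C/C(=O)N1CCOCC1 | intermediate
14 | (2E,5S,6E,9S,10E,13S)-5-(tert-butyldimethylsilyloxy)-3,7,11-trimethyl-9,13-bis(triethylsilyloxy)pentadeca-2,6,10,14-tetraenal | C=C[C@@H](O[Si](CC)(CC)CC)C/C(C)=C/[C@@H](O[Si](CC)(CC)CC)C/C(C)=C/[C@@H](O[Si](C)(C)C(C)(C)C)C/C(C)=C/C=O | intermediate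
15 | methyl 2-(bromomethyl)prop-2-enoate | C=C(CBr)C(=O)OC | starting material
16 | methyl (2Z,4S,6E,8S,10E,12S,14E)-2-(bromomethyl)-12-(tert-butyldimethylsilyloxy)-6,10,14-trimethyl-16-oxo-4,8-bis(triethylsilyloxy)hexadeca-2,6,10,14-tetraenoate | COC(=O)/C(CBr)=C/[C@@H](O[Si](CC)(CC)CC)C/C(C)=C/[C@@H](O[Si](CC)(CC)CC)C/C(C)=C/[C@@H](O[Si](C)(C)C(C)(C)C)C/C(C)=C/C=O | intermediate
17 | allylchromium dichloride derived from 16 (CrCl2 on C17 in place of Br) | COC(=O)/C(C[Cr](Cl)Cl)=C/[C@@H](O[Si](CC)(CC)CC)C/C(C)=C/[C@@H](O[Si](CC)(CC)CC)C/C(C)=C/[C@@H](O[Si](C)(C)C(C)(C)C)C/C(C)=C/C=O | intermediate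
18 | methyl 2-[(1R,2R,3E,6S,7E,10S,11E,14S)-6-(tert-butyldimethylsilyloxy)-2-hydroxy-4,8,12-trimethyl-10,14-bis(triethylsilyloxy)cyclotetradeca-3,7,11-trien-1-yl]prop-2-enoate | C=C(C(=O)OC)[C@@H]1[C@H](O)/C=C(\C)C[C@H](O[Si](C)(C)C(C)(C)C)/C=C(\C)C[C@H](O[Si](CC)(CC)CC)/C=C(\C)C[C@@H]1O[Si](CC)(CC)CC | intermediate
19 | 2-[(1R,2R,3E,6S,7E,10S,11E,14S)-6-(tert-butyldimethylsilyloxy)-2-hydroxy-4,8,12-trimethyl-10,14-bis(triethylsilyloxy)cyclotetradeca-3,7,11-trien-1-yl]prop-2-enoic acid | C=C(C(=O)O)[C@@H]1[C@H](O)/C=C(\C)C[C@H](O[Si](C)(C)C(C)(C)C)/C=C(\C)C[C@H](O[Si](CC)(CC)CC)/C=C(\C)C[C@@H]1O[Si](CC)(CC)CC | intermediate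
20 | zwitterion of 19 with O2 bound to triphenylphosphonium and the carboxyl as carboxylate | C=C(C(=O)[O-])[C@@H]1[C@H](O[P+](c2ccccc2)(c2ccccc2)c2ccccc2)/C=C(\C)C[C@H](O[Si](C)(C)C(C)(C)C)/C=C(\C)C[C@H](O[Si](CC)(CC)CC)/C=C(\C)C[C@@H]1O[Si](CC)(CC)CC | intermediate
21 | (1R,2S,6S,10S,14S) trans-fused α-methylene-γ-lactone (lactone O on C2, C15 on C1) of the 3E,7E,11E-4,8,12-trimethylcyclotetradecatriene, 6-OTBS, 10,14-bis-OTES | C=C1C(=O)O[C@H]2/C=C(\C)C[C@H](O[Si](C)(C)C(C)(C)C)/C=C(\C)C[C@H](O[Si](CC)(CC)CC)/C=C(\C)C[C@H](O[Si](CC)(CC)CC)[C@H]12 | intermediate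
22 | (1S,2S,6S,10S,14S) trans-fused lactone as 21 but with free hydroxyls at C10 and C14, 6-OTBS | C=C1C(=O)O[C@H]2/C=C(\C)C[C@H](O[Si](C)(C)C(C)(C)C)/C=C(\C)C[C@H](O)/C=C(\C)C[C@H](O)[C@H]12 | intermediate
23 | (1S,2S,6S,10S,14S) trans-fused lactone with acetates at C10 and C14, 6-OTBS | C=C1C(=O)O[C@H]2/C=C(\C)C[C@H](O[Si](C)(C)C(C)(C)C)/C=C(\C)C[C@H](OC(C)=O)/C=C(\C)C[C@H](OC(C)=O)[C@H]12 | intermediate
24 | CNP0418981.1, (1S,2S,6S,10S,14S) trans-fused lactone with acetates at C10 and C14 and free 6-OH | C=C1C(=O)O[C@H]2/C=C(\C)C[C@H](O)/C=C(\C)C[C@H](OC(C)=O)/C=C(\C)C[C@H](OC(C)=O)[C@H]12 | target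

Total step count: 18. Longest linear sequence: 18 steps (from 1 through 3 and 4 to 24; 16 steps counted from acrolein 5).

Steps most likely to fail

Step 13. What may go wrong is attack of the aldehyde on the wrong face of the allyl unit, so that the C14-to-C1 relay is lost, or oligomerisation instead of ring closure. The fallback sets out from 16 and comes back at 18. It replaces the closed chromium chair by an open, Lewis-acid-mediated transition state: Pd(PPh3)4-catalysed stannylation of the allylic bromide with Me3SnSnMe3 (THF, rt) gives the allylstannane F1. F1 is then cyclised with BF3·OEt2 (CH2Cl2, −78 °C, high dilution) through an antiperiplanar SE2′ addition, which is likewise syn-selective but responds differently to the C14 substituent, to give 18.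

Step 15. What may go wrong is activation of the carboxyl group instead of the alcohol, so that the ring closes through the acyl carbon with retention, or elimination of the activated allylic alcohol. The fallback sets out from 19 and comes back at 21. The acid 19 is deliberately closed through the acyl carbon (EDC·HCl, DMAP, CH2Cl2) to the cis-fused lactone F2. F2 is then equilibrated with Pd(PPh3)4 (THF, 50 °C): zerovalent palladium ionises the allylic lactone C2–O bond, the carboxylate returns to the π-allyl complex on either face, and re-closure, which again forms the O–C2 bond, should deliver the more stable trans-fused lactone 21. The silyl ethers are inert to the catalyst.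

Step 12. What may go wrong is slow cross-metathesis at the hindered allylic silyl ether, so that the carbene decomposes before it couples to the 1,1-disubstituted acrylate. The fallback sets out from 4 and comes back at 16. It builds the bromo-enoate by aldehyde chemistry instead of metathesis, which requires C1 to be carried as a protected alcohol from the start:
- Commercial (4-methoxybenzyloxy)acetaldehyde (COc1ccc(cc1)COCC=O) and 4 under the conditions of step 3 give the aldol adduct F3.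
- The operations of steps 4–11 then give in turn the silyl ether F4, the enal F5, the second aldol adduct F6, the bis-silyl ether F7, the enal F8, the third aldol adduct F9, the TBS ether F10 and the enal F11.
- DDQ (CH2Cl2/pH 7 buffer) frees the primary alcohol F12, and DMP oxidation gives the dialdehyde F13.
- A Morita–Baylis–Hillman reaction with methyl acrylate and DABCO at the more electrophilic α-silyloxy aldehyde gives the allylic alcohol F14.
- NBS/Me2S (CH2Cl2, 0 °C) converts F14 with allylic transposition into 16.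

Further compounds
F1 | step 13 | methyl (2Z,4S,6E,8S,10E,12S,14E)-12-(tert-butyldimethylsilyloxy)-6,10,14-trimethyl-16-oxo-4,8-bis(triethylsilyloxy)-2-[(trimethylstannyl)methyl]hexadeca-2,6,10,14-tetraenoate | COC(=O)/C(C[Sn](C)(C)C)=C/[C@@H](O[Si](CC)(CC)CC)C/C(C)=C/[C@@H](O[Si](CC)(CC)CC)C/C(C)=C/[C@@H](O[Si](C)(C)C(C)(C)C)C/C(C)=C/C=O
F2 | step 15 | (1R,2R,6S,10S,14S) cis-fused lactone, the C2 epimer of 21 | C=C1C(=O)O[C@@H]2/C=C(\C)C[C@H](O[Si](C)(C)C(C)(C)C)/C=C(\C)C[C@H](O[Si](CC)(CC)CC)/C=C(\C)C[C@H](O[Si](CC)(CC)CC)[C@H]12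
F3 | step 12 | (2E,5S)-5-hydroxy-6-(4-methoxybenzyloxy)-3-methyl-1-(morpholin-4-yl)hex-2-en-1-one | COc1ccc(cc1)COC[C@@H](O)C/C(C)=C/C(=O)N1CCOCC1
F4 | step 12 | (2E,5S)-6-(4-methoxybenzyloxy)-3-methyl-1-(morpholin-4-yl)-5-(triethylsilyloxy)hex-2-en-1-one | COc1ccc(cc1)COC[C@@H](O[Si](CC)(CC)CC)C/C(C)=C/C(=O)N1CCOCC1
F5 | step 12 | (2E,5S)-6-(4-methoxybenzyloxy)-3-methyl-5-(triethylsilyloxy)hex-2-enal | COc1ccc(cc1)COC[C@@H](O[Si](CC)(CC)CC)C/C(C)=C/C=O
F6 | step 12 | (2E,5S,6E,9S)-5-hydroxy-10-(4-methoxybenzyloxy)-3,7-dimethyl-1-(morpholin-4-yl)-9-(triethylsilyloxy)deca-2,6-dien-1-one | COc1ccc(cc1)COC[C@@H](O[Si](CC)(CC)CC)C/C(C)=C/[C@@H](O)C/C(C)=C/C(=O)N1CCOCC1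
F7 | step 12 | (2E,5S,6E,9S)-10-(4-methoxybenzyloxy)-3,7-dimethyl-1-(morpholin-4-yl)-5,9-bis(triethylsilyloxy)deca-2,6-dien-1-one | COc1ccc(cc1)COC[C@@H](O[Si](CC)(CC)CC)C/C(C)=C/[C@@H](O[Si](CC)(CC)CC)C/C(C)=C/C(=O)N1CCOCC1
F8 | step 12 | (2E,5S,6E,9S)-10-(4-methoxybenzyloxy)-3,7-dimethyl-5,9-bis(triethylsilyloxy)deca-2,6-dienal | COc1ccc(cc1)COC[C@@H](O[Si](CC)(CC)CC)C/C(C)=C/[C@@H](O[Si](CC)(CC)CC)C/C(C)=C/C=O
F9 | step 12 | (2E,5S,6E,9S,10E,13S)-5-hydroxy-14-(4-methoxybenzyloxy)-3,7,11-trimethyl-1-(morpholin-4-yl)-9,13-bis(triethylsilyloxy)tetradeca-2,6,10-trien-1-one | COc1ccc(cc1)COC[C@@H](O[Si](CC)(CC)CC)C/C(C)=C/[C@@H](O[Si](CC)(CC)CC)C/C(C)=C/[C@@H](O)C/C(C)=C/C(=O)N1CCOCC1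
F10 | step 12 | (2E,5S,6E,9S,10E,13S)-5-(tert-butyldimethylsilyloxy)-14-(4-methoxybenzyloxy)-3,7,11-trimethyl-1-(morpholin-4-yl)-9,13-bis(triethylsilyloxy)tetradeca-2,6,10-trien-1-one | COc1ccc(cc1)COC[C@@H](O[Si](CC)(CC)CC)C/C(C)=C/[C@@H](O[Si](CC)(CC)CC)C/C(C)=C/[C@@H](O[Si](C)(C)C(C)(C)C)C/C(C)=C/C(=O)N1CCOCC1
F11 | step 12 | (2E,5S,6E,9S,10E,13S)-5-(tert-butyldimethylsilyloxy)-14-(4-methoxybenzyloxy)-3,7,11-trimethyl-9,13-bis(triethylsilyloxy)tetradeca-2,6,10-trienal | COc1ccc(cc1)COC[C@@H](O[Si](CC)(CC)CC)C/C(C)=C/[C@@H](O[Si](CC)(CC)CC)C/C(C)=C/[C@@H](O[Si](C)(C)C(C)(C)C)C/C(C)=C/C=O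
F12 | step 12 | (2E,5S,6E,9S,10E,13S)-5-(tert-butyldimethylsilyloxy)-14-hydroxy-3,7,11-trimethyl-9,13-bis(triethylsilyloxy)tetradeca-2,6,10-trienal | OC[C@@H](O[Si](CC)(CC)CC)C/C(C)=C/[C@@H](O[Si](CC)(CC)CC)C/C(C)=C/[C@@H](O[Si](C)(C)C(C)(C)C)C/C(C)=C/C=O
F13 | step 12 | (2E,5S,6E,9S,10E,13S)-5-(tert-butyldimethylsilyloxy)-3,7,11-trimethyl-9,13-bis(triethylsilyloxy)tetradeca-2,6,10-trienedial | O=C[C@@H](O[Si](CC)(CC)CC)C/C(C)=C/[C@@H](O[Si](CC)(CC)CC)C/C(C)=C/[C@@H](O[Si](C)(C)C(C)(C)C)C/C(C)=C/C=O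
F14 | step 12 | methyl (4S,6E,8S,10E,12S,14E)-12-(tert-butyldimethylsilyloxy)-3-hydroxy-6,10,14-trimethyl-2-methylidene-16-oxo-4,8-bis(triethylsilyloxy)hexadeca-6,10,14-trienoate (both C3 epimers) | C=C(C(=O)OC)C(O)[C@@H](O[Si](CC)(CC)CC)C/C(C)=C/[C@@H](O[Si](CC)(CC)CC)C/C(C)=C/[C@@H](O[Si](C)(C)C(C)(C)C)C/C(C)=C/C=O
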